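**Strategy.** The dihydrofuran ring (O1, C2, C3, C3a, C7a) is opened at C2–C3 and O1–C7a. Two features are exploited: the anti-dioxygenated C2–C3 pair, with C2 allylic to the propenyl unit, is the retron of an aldehyde α-acyloxyallylation, and O1–C7a lies para to C5 of the benzene ring, whose side chain is carried as an acetyl group activating an aryl fluoride. In one flask, chromium-catalysed enantioselective addition of 3-bromo-2-methylpropenyl acetate to 5-acetyl-2-fluorobenzaldehyde forms C2–C3 and both ring stereocentres; fluoride then frees the C3 oxygen, the acetyl group shifts onto it from the future ring oxygen, and that oxygen closes the ring by SNAr. Ketone reduction, tigloylation and allylic oxidation follow.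

Key step: step 3

Assumption: L* is (S,S)-1,8-bis(4-isopropyl-4,5-dihydrooxazol-2-yl)-3,6-diphenyl-9H-carbazole; its sense of induction with reagent 7 has to be assigned on the first run, and the ligand enantiomer that gives Si-face addition to the aldehyde (3R) is the one used (both are made from valinol).

**Step 1**
Reactants: 1 5-bromo-2-fluorobenzaldehyde; 2 tributyl(1-ethoxyvinyl)stannane
Product: 4 5-acetyl-2-fluorobenzaldehyde, via enol ether 3 (not isolated)
Conditions: PdCl2(PPh3)2 (3 mol %), toluene, 100 °C; then 1 M HCl, THF, rt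
Reagents that add atoms: water, O
Why: Stille coupling of the aryl bromide with the α-ethoxyvinyl stannane (an acetyl anion equivalent) tolerates the aldehyde and the C–F bond, and mild aqueous acid should hydrolyse the enol ether to the methyl ketone.

**Step 2**
Reactants: 5 methacrolein; 6 acetyl bromide
Product: 7 3-bromo-2-methylprop-1-en-1-yl acetate (E/Z mixture)
Conditions: ZnCl2 (2 mol %), CH2Cl2, −20 °C → rt
Reagents that add atoms: none
Why: Lewis-acid-catalysed conjugate (1,4) addition of the acyl bromide to the enal (O-acylation, then bromide capture at the terminal carbon) should give the γ-acetoxyallyl bromide, whose alkene geometry is irrelevant because both isomers converge on the same allylchromium species.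

**Step 3**
Reactants: 4 5-acetyl-2-fluorobenzaldehyde; 7 3-bromo-2-methylprop-1-en-1-yl acetate
Product: 11 (2S,3R)-5-acetyl-2-(prop-1-en-2-yl)-2,3-dihydro-1-benzofuran-3-yl acetate, via silyl ether 8 (not isolated), via hydroxy acetate 9 (not isolated), via migrated acetate 10 (not isolated)
Conditions: 7 (1.3 equiv), CrCl2 (10 mol %), L* (11 mol %), i-Pr2NEt (30 mol %), Mn (2 equiv), Me3SiCl (1.5 equiv), THF, 0 °C → rt; then CsF (4 equiv), DMF, 50 °C, same flask
Reagents that add atoms: none
Why: Divalent chromium (regenerated by Mn, released from the product by Me3SiCl) turns 7 into a γ-acetoxy-β-methylallyl trivalent chromium species that adds through its γ-carbon to the aldehyde of 4 and forms C2–C3 as silyl ether 8; CsF then desilylates, the C3 alkoxide takes over the acetyl group through a five-membered orthoester anion (9 to 10), and the freed alkoxide on C2 displaces fluoride at C7a by addition–elimination, forming O1–C7a. The closest known reaction types are the catalytic asymmetric Nozaki–Hiyama–Kishi addition of 3-halopropenyl esters to aldehydes, the base-induced 1,2-acyl shift of diol monoesters and the intramolecular SNAr etherification of activated 2-fluoroaryl alkoxides. The dihydrofuran ring closes in a 5-exo-trig mode by attack of O1 on C7a, whose Meisenheimer intermediate is stabilised by the para acetyl group. C3 (R) is set by the chiral ligand on chromium, which should direct the allyl group to the Si face of the aldehyde, and C2 (S) by the closed chair transition state of the (E)-γ-acetoxyallyl chromium species, which gives the anti adduct that maps onto the 2,3-trans ring; both centres are untouched afterwards because the later events occur at oxygen only. The step needs addition to the aldehyde and not the ketone (intrinsic to allylchromium reagents), ring closure through the C2 oxygen only (the C3 oxygen could close no more than a four-membered ring, so the reversible acetyl shift is drained by the irreversible cyclisation) and a labile C–F bond (secured by the para acetyl group).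

**Step 4**
Reactants: 11 (2S,3R)-5-acetyl-2-(prop-1-en-2-yl)-2,3-dihydro-1-benzofuran-3-yl acetate
Product: 12 (2S,3R)-5-[(1R)-1-hydroxyethyl]-2-(prop-1-en-2-yl)-2,3-dihydro-1-benzofuran-3-yl acetate
Conditions: RuCl(p-cymene)[(R,R)-TsDPEN] (1 mol %), HCO2H/Et3N (5:2), EtOAc, rt
Reagents that add atoms: none
Why: Noyori-type asymmetric transfer hydrogenation reduces only the aryl methyl ketone (acetate, aryl ether and 1,1-disubstituted alkene are inert), and the (R,R)-configured catalyst is expected to give the (R)-carbinol, as with other aryl methyl ketones, independently of the remote ring stereocentres.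

**Step 5**
Reactants: 12 (2S,3R)-5-[(1R)-1-hydroxyethyl]-2-(prop-1-en-2-yl)-2,3-dihydro-1-benzofuran-3-yl acetate; 13 tiglic acid
Product: 14 (1R)-1-[(2S,3R)-3-acetoxy-2-(prop-1-en-2-yl)-2,3-dihydro-1-benzofuran-5-yl]ethyl (E)-2-methylbut-2-enoate
Conditions: DCC, DMAP (cat.), CH2Cl2, 0 °C → rt
Reagents that add atoms: none
Why: Steglich esterification acylates the secondary benzylic alcohol under neutral conditions with retention at the carbinol carbon and should neither isomerise the (E)-configured acyl group nor touch the C3 acetate.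

**Step 6**
Reactants: 14 (1R)-1-[(2S,3R)-3-acetoxy-2-(prop-1-en-2-yl)-2,3-dihydro-1-benzofuran-5-yl]ethyl (E)-2-methylbut-2-enoate
Product: 16 (1R)-1-[(2S,3R)-3-acetoxy-2-(3-oxoprop-1-en-2-yl)-2,3-dihydro-1-benzofuran-5-yl]ethyl (E)-2-methylbut-2-enoate (target), via allylic alcohol 15 (not isolated)
Conditions: SeO2 (0.5 equiv), t-BuOOH (3 equiv), CH2Cl2, rt; filter; then MnO2, CH2Cl2, rt
Reagents that add atoms: selenium dioxide, O=[Se]=O (delivers the oxygen); tert-butyl hydroperoxide, CC(C)(C)OO (terminal oxidant)
Why: Selenium dioxide allylic oxidation (ene reaction, then [2,3]-sigmatropic shift) should attack the electron-rich 1,1-disubstituted alkene at its methyl group in preference to the deactivated C2–H and the electron-poor tiglate, and MnO2 completes the oxidation of the primary allylic alcohol to the enal without touching a stereocentre.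

**Compound list**
1 | 5-bromo-2-fluorobenzaldehyde | O=Cc1cc(Br)ccc1F | starting material
2 | tributyl(1-ethoxyvinyl)stannane | CCCC[Sn](CCCC)(CCCC)C(=C)OCC | starting material
3 | 5-(1-ethoxyvinyl)-2-fluorobenzaldehyde | C=C(OCC)c1ccc(F)c(C=O)c1 | intermediate (not isolated)
4 | 5-acetyl-2-fluorobenzaldehyde | CC(=O)c1ccc(F)c(C=O)c1 | intermediate
5 | methacrolein (2-methylprop-2-enal) | CC(=C)C=O | starting material
6 | acetyl bromide | CC(=O)Br | starting material
7 | 3-bromo-2-methylprop-1-en-1-yl acetate (E/Z mixture) | CC(=O)OC=C(C)CBr | intermediate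
8 | (1R,2S)-1-(5-acetyl-2-fluorophenyl)-3-methyl-1-(trimethylsilyloxy)but-3-en-2-yl acetate | C=C(C)[C@H](OC(C)=O)[C@H](O[Si](C)(C)C)c1cc(C(C)=O)ccc1F | intermediate (not isolated)
9 | (1R,2S)-1-(5-acetyl-2-fluorophenyl)-1-hydroxy-3-methylbut-3-en-2-yl acetate (present as its alkoxide) | C=C(C)[C@H](OC(C)=O)[C@H](O)c1cc(C(C)=O)ccc1F | intermediate (not isolated)
10 | (1R,2S)-1-(5-acetyl-2-fluorophenyl)-2-hydroxy-3-methylbut-3-en-1-yl acetate (present as its alkoxide) | C=C(C)[C@H](O)[C@H](OC(C)=O)c1cc(C(C)=O)ccc1F | intermediate (not isolated)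
11 | (2S,3R)-5-acetyl-2-(prop-1-en-2-yl)-2,3-dihydro-1-benzofuran-3-yl acetate | C=C(C)[C@@H]1Oc2ccc(C(C)=O)cc2[C@H]1OC(C)=O | intermediate
12 | (2S,3R)-5-[(1R)-1-hydroxyethyl]-2-(prop-1-en-2-yl)-2,3-dihydro-1-benzofuran-3-yl acetate | C=C(C)[C@@H]1Oc2ccc([C@@H](C)O)cc2[C@H]1OC(C)=O | intermediate
13 | tiglic acid ((E)-2-methylbut-2-enoic acid) | C/C=C(\C)C(=O)O | starting material
14 | (1R)-1-[(2S,3R)-3-acetoxy-2-(prop-1-en-2-yl)-2,3-dihydro-1-benzofuran-5-yl]ethyl (E)-2-methylbut-2-enoate | C=C(C)[C@@H]1Oc2ccc([C@@H](C)OC(=O)/C(C)=C/C)cc2[C@H]1OC(C)=O | intermediate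
15 | (1R)-1-[(2S,3R)-3-acetoxy-2-(3-hydroxyprop-1-en-2-yl)-2,3-dihydro-1-benzofuran-5-yl]ethyl (E)-2-methylbut-2-enoate | C=C(CO)[C@@H]1Oc2ccc([C@@H](C)OC(=O)/C(C)=C/C)cc2[C@H]1OC(C)=O | intermediate (not isolated)
16 | (1R)-1-[(2S,3R)-3-acetoxy-2-(3-oxoprop-1-en-2-yl)-2,3-dihydro-1-benzofuran-5-yl]ethyl (E)-2-methylbut-2-enoate | C=C(C=O)[C@@H]1Oc2ccc([C@@H](C)OC(=O)/C(C)=C/C)cc2[C@H]1OC(C)=O | target

**Step count.** Total: 6 steps. Longest linear sequence: 5 steps (steps 1, 3, 4, 5, 6, from compound 1).

**Steps most likely to fail**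

1. Step 3. The chromium addition may show poor facial selectivity on the aldehyde or eroded anti selectivity with the 2-methyl-substituted acetoxyallyl reagent, and the acetate may be cleaved during the fluoride stage. The fallback sets out from 4 and 5 and comes back at 11. Aldehyde 4 and methacrolein 5 are joined in a racemic, anti-selective chromium-mediated cross-pinacol-type coupling (CrCl2, Et3SiCl, DMF, rt). The enal is reduced to a γ-silyloxyallyl chromium species, which should give racemic anti-1-(5-acetyl-2-fluorophenyl)-3-methyl-2-(triethylsilyloxy)but-3-en-1-ol F1. CsF in DMF at 60 °C removes the silyl group and closes the ring by SNAr to racemic trans-5-acetyl-2-(prop-1-en-2-yl)-2,3-dihydro-1-benzofuran-3-ol F2. Lipase-catalysed kinetic resolution (Burkholderia cepacia lipase, vinyl acetate, MTBE, 30 °C) is expected, by the empirical rule for acylation of secondary alcohols, to leave the (2S,3R)-alcohol F3 and to acetylate its enantiomer to the (2R,3S)-acetate F4. F3 is then acetylated (Ac2O, pyridine, DMAP) to 11. Should the enzyme show the opposite preference, its acetate is 11 itself. If only acetate loss occurs in step 3, the same chemical acetylation restores 11.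

2. Step 6. Oxidation may occur at the wrong allylic site or on the tiglate, may overrun, or the selenous acid may ionise the benzylic esters. The fallback sets out from 14 and comes back at 16. Ene-type allylic chlorination of the isopropenyl group with hypochlorous acid made in the flask (Ca(OCl)2, CO2, CH2Cl2/H2O, 0 °C) should give (1R)-1-[(2S,3R)-3-acetoxy-2-(3-chloroprop-1-en-2-yl)-2,3-dihydro-1-benzofuran-5-yl]ethyl (E)-2-methylbut-2-enoate F5. Kornblum-type oxidation of this allylic chloride with N-methylmorpholine N-oxide (NaI cat., MeCN, rt) should give 16.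

3. Step 5. Acylation by the α-branched unsaturated acid may be slow (N-acylurea formation), and the para-alkoxybenzylic carbinol may ionise. The fallback sets out from 12 and comes back at 14. Steglich acylation with the unhindered, saturated 2-(diethoxyphosphoryl)propanoic acid (DCC, DMAP, CH2Cl2) should give (1R)-1-[(2S,3R)-3-acetoxy-2-(prop-1-en-2-yl)-2,3-dihydro-1-benzofuran-5-yl]ethyl 2-(diethoxyphosphoryl)propanoate F6. Horner–Wadsworth–Emmons olefination with acetaldehyde (LiCl, DBU, MeCN, 0 °C) should then build the (E)-2-methylbut-2-enoate and give 14.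

**Further compounds**
F1 | step 3 | racemic (1R*,2S*)-1-(5-acetyl-2-fluorophenyl)-3-methyl-2-(triethylsilyloxy)but-3-en-1-ol (one enantiomer drawn) | C=C(C)[C@H](O[Si](CC)(CC)CC)[C@H](O)c1cc(C(C)=O)ccc1F
F2 | step 3 | racemic trans-1-[3-hydroxy-2-(prop-1-en-2-yl)-2,3-dihydro-1-benzofuran-5-yl]ethan-1-one (one enantiomer drawn) | C=C(C)[C@@H]1Oc2ccc(C(C)=O)cc2[C@H]1O
F3 | step 3 | 1-[(2S,3R)-3-hydroxy-2-(prop-1-en-2-yl)-2,3-dihydro-1-benzofuran-5-yl]ethan-1-one | C=C(C)[C@@H]1Oc2ccc(C(C)=O)cc2[C@H]1O
F4 | step 3 | (2R,3S)-5-acetyl-2-(prop-1-en-2-yl)-2,3-dihydro-1-benzofuran-3-yl acetate | C=C(C)[C@H]1Oc2ccc(C(C)=O)cc2[C@@H]1OC(C)=O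
F5 | step 6 | (1R)-1-[(2S,3R)-3-acetoxy-2-(3-chloroprop-1-en-2-yl)-2,3-dihydro-1-benzofuran-5-yl]ethyl (E)-2-methylbut-2-enoate | C=C(CCl)[C@@H]1Oc2ccc([C@@H](C)OC(=O)/C(C)=C/C)cc2[C@H]1OC(C)=O
F6 | step 5 | (1R)-1-[(2S,3R)-3-acetoxy-2-(prop-1-en-2-yl)-2,3-dihydro-1-benzofuran-5-yl]ethyl 2-(diethoxyphosphoryl)propanoate (epimers at the phosphonate carbon) | C=C(C)[C@@H]1Oc2ccc([C@@H](C)OC(=O)C(C)P(=O)(OCC)OCC)cc2[C@H]1OC(C)=O
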